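The target is disconnected at the cyclohexene ring of its bicyclo[2.2.2]octene (C(Me)=CH bridge, two bridgeheads, CH2 and CH(i-Pr)): the i-Pr methine, that CH and the neighbouring CH2 are read as a former gem-dimethylcyclopropane. In one operation a cycloheptatriene with a ring CMe2 contracts by 6π electrocyclisation to its norcaradiene, which (+)-altholactone traps by [4+2] cycloaddition, giving the bicyclooctene, the lactone fusion and six stereocentres. The precursor is 1-(dimethoxymethyl)-3,7,7-trimethylcycloheptatriene (from eucarvone); its masked formyl group later steers a retro-ene opening of one cyclopropane bond to the isopropenyl group and is removed by decarbonylation.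

Key step: step 11

Remark: (+)-Ipc2BOMe, the L-fructose-derived (ent-)Shi ketone, Grubbs II and the Rh complexes are taken as purchasable reagents; the cycloheptatriene is assumed to react in its usual norcaradiene mode.

Step 1
Reactants: 1 (E)-cinnamaldehyde
Product: 2 (3S,4S,E)-4-(methoxymethoxy)-1-phenylhexa-1,5-dien-3-ol
Conditions: CH2=CHCH2OMOM, s-BuLi, THF, −78 °C; (+)-Ipc2BOMe; BF3·OEt2; then 1, −78 °C; NaOH, H2O2
Reagents that add atoms: 3-(methoxymethoxy)prop-1-ene, C=CCOCOC
Why: Brown γ-alkoxyallylboration through a chair Zimmerman–Traxler transition state: the Z-alkoxyallyl unit should give the syn (threo) mono-protected diol, and the Ipc groups derived from (−)-α-pinene should direct attack to the Re face of the aldehyde, setting both carbinol centres.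

Step 2
Reactants: 2 (3S,4S,E)-4-(methoxymethoxy)-1-phenylhexa-1,5-dien-3-ol
Product: 3 (3S,4S,E)-4-(methoxymethoxy)-1-phenylhexa-1,5-dien-3-yl prop-2-enoate
Conditions: acryloyl chloride, Et3N, DMAP (cat.), CH2Cl2, 0 °C
Reagents that add atoms: acryloyl chloride, C=CC(=O)Cl
Why: Standard O-acylation of the free secondary alcohol installs the acrylate needed for ring closure without touching either stereocentre.

Step 3
Reactants: 3 (3S,4S,E)-4-(methoxymethoxy)-1-phenylhexa-1,5-dien-3-yl prop-2-enoate
Product: 4 (1R,2S)-2-(methoxymethoxy)-1-[(2R,3S)-3-phenyloxiran-2-yl]but-3-en-1-yl prop-2-enoate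
Conditions: ent-Shi ketone (30 mol%), Oxone, K2CO3, Bu4NHSO4, MeCN–DMM/borate buffer, 0 °C
Reagents that add atoms: potassium peroxymonosulfate (Oxone), [K+].[O-]S(=O)(=O)OO
Why: Shi asymmetric epoxidation: the dioxirane should epoxidise only the electron-rich trans-styrenyl alkene (acrylate and terminal vinyl are poor substrates), and its spiro transition state should deliver oxygen under reagent control to the face that makes the benzylic carbon S, the mirror image of what the D-fructose catalyst gives with trans-styrenes.

Step 4
Reactants: 4 (1R,2S)-2-(methoxymethoxy)-1-[(2R,3S)-3-phenyloxiran-2-yl]but-3-en-1-yl prop-2-enoate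
Product: 5 (5S,6R)-5-(methoxymethoxy)-6-[(2R,3S)-3-phenyloxiran-2-yl]-5,6-dihydro-2H-pyran-2-one
Conditions: Grubbs II (5 mol%), CH2Cl2, 40 °C
Reagents that add atoms: none
Why: Ring-closing metathesis of the acrylate with the neighbouring vinyl group should close the six-membered unsaturated lactone (epoxide tolerated) with loss of ethene and no change at the stereocentres.

Step 5
Reactants: 5 (5S,6R)-5-(methoxymethoxy)-6-[(2R,3S)-3-phenyloxiran-2-yl]-5,6-dihydro-2H-pyran-2-one
Product: 7 (+)-altholactone, via altholactone MOM ether 6 (not isolated)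
Conditions: CSA (0.2 equiv), CH2Cl2, 0 °C → rt; then MeOH, HCl (cat.), 40 °C
Reagents that add atoms: none
Why: Acid-catalysed 5-endo epoxide opening: the MOM ether oxygen attacks the activated benzylic carbon with inversion (2,3-trans tetrahydrofuran, cis-fused to the lactone), the expelled methoxymethyl cation is taken up by the new hydroxyl (6), and methanolic HCl then cleaves that acetal.

Step 6
Reactants: 8 (R)-(−)-carvone
Product: 9 (5R)-5-(2-bromopropan-2-yl)-2-methylcyclohex-2-en-1-one (carvone hydrobromide)
Conditions: HBr (33% in AcOH), 0 °C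
Reagents that add atoms: hydrogen bromide, Br
Why: Markovnikov addition of HBr to the 1,1-disubstituted isopropenyl alkene gives the tertiary bromide and leaves the enone untouched.

Step 7
Reactants: 9 carvone hydrobromide
Product: 11 eucarvone (2,6,6-trimethylcyclohepta-2,4-dien-1-one), via car-3-en-2-one 10 (not isolated)
Conditions: KOH, MeOH, 0 °C → reflux
Reagents that add atoms: none
Why: Classical eucarvone synthesis: the α′-enolate displaces the tertiary bromide to form the cyclopropane of 10, whose dienolate opens by 6π electrocyclic ring expansion to the achiral cycloheptadienone (the carvone stereocentre is deliberately erased).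

Step 8
Reactants: 11 eucarvone
Product: 12 7-(hydroxymethylidene)-2,6,6-trimethylcyclohepta-2,4-dien-1-one
Conditions: NaH, HCO2Et, EtOH (cat.), Et2O, 0 °C → rt; aq. HCl
Reagents that add atoms: ethyl formate, CCOC=O
Why: Crossed Claisen formylation at C-7, the only enolisable position of eucarvone, driven by formation of the chelated hydroxymethylene β-keto aldehyde enolate.

Step 9
Reactants: 12 7-(hydroxymethylidene)-2,6,6-trimethylcyclohepta-2,4-dien-1-one
Product: 13 7-(methoxymethylidene)-2,6,6-trimethylcyclohepta-2,4-dien-1-one
Conditions: Me2SO4, K2CO3, acetone, reflux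
Reagents that add atoms: dimethyl sulfate, COS(=O)(=O)OC
Why: O-Alkylation of the hydroxymethylene enolate with a hard methylating agent gives the methoxymethylene ketone (vinylogous ester) needed for carbonyl transposition.

Step 10
Reactants: 13 7-(methoxymethylidene)-2,6,6-trimethylcyclohepta-2,4-dien-1-one
Product: 15 1-(dimethoxymethyl)-3,7,7-trimethylcyclohepta-1,3,5-triene, via dienol 14 (not isolated)
Conditions: NaBH4, CeCl3·7H2O, MeOH, −40 °C; then HC(OMe)3, CSA, 0 °C
Reagents that add atoms: methanol, CO
Why: Luche 1,2-reduction of the vinylogous ester carbonyl, then acid ionisation of the bis-allylic alcohol 14 to an oxocarbenium–dienyl cation that methanol captures at the acetal carbon (Stork–Danheiser-type 1,3-transposition), leaving the conjugated triene with the masked formyl group on the terminus next to CMe2.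

Step 11
Reactants: 7 (+)-altholactone; 15 1-(dimethoxymethyl)-3,7,7-trimethylcyclohepta-1,3,5-triene
Product: 17 cyclopropane-fused Diels–Alder adduct, via norcaradiene 16 (not isolated)
Conditions: 15 (4 equiv), BHT, PhMe, 150 °C, sealed tube
Reagents that add atoms: none
Why: Thermal disrotatory 6π electrocyclisation turns the seven-membered ring of 15 into the six-membered diene ring of norcaradiene 16 (ring contraction, with CMe2 pushed out into a fused cyclopropane), and 16 is drained from the equilibrium by suprafacial [4+2] addition to the enoate of 7; the closest known reaction type is the Diels–Alder reaction of cycloheptatrienes through their norcaradiene tautomers with acrylate-type dienophiles. The cyclopropane closes by the electrocyclisation (bond between the two triene termini), and the two further six-membered rings of the bicyclo[2.2.2]octene close by the concerted [4+2] cycloaddition. The two bridgeheads and the two lactone ring-fusion centres follow from an endo transition state (lactone carbonyl under the diene, towards the new C(Me)=CH bridge) on the convex face of 7, anti to its fused tetrahydrofuran; the two cyclopropane centres follow from attack on the diene face anti to CMe2, so the future isopropyl carbon ends syn to the C(Me)=CH bridge. Regioselectivity is required: the diene terminus next to C–Me must bond to the lactone β-carbon (para orientation), which the 3-methyl group and the asynchronous enoate transition state favour, and this choice also selects one enantiomer of the rapidly racemising norcaradiene. [4+2] rather than [6+2] or [6+4] addition is the normal thermal behaviour of 7,7-disubstituted cycloheptatrienes, which also cannot undergo 1,5-hydrogen shifts.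

Step 12
Reactants: 17 cyclopropane-fused Diels–Alder adduct
Product: 20 isopropenyl aldehyde, via cyclopropanecarbaldehyde 18 (not isolated), via enol 19 (not isolated)
Conditions: AcOH–H2O (4:1), rt; then o-xylene, BHT, 190 °C, sealed tube
Reagents that add atoms: water, O
Why: Acetal hydrolysis gives 18, which on heating undergoes the homo-[1,5]-hydrogen shift (retro-ene, enolene rearrangement) of a cis-2-methylcyclopropyl carbonyl compound: only the bond between the formyl-bearing carbon and CMe2 can break, so CMe2 stays on the other ring carbon with retention as an isopropenyl group and enol 19 tautomerises to 20.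

Step 13
Reactants: 20 isopropenyl aldehyde
Product: 21 isopropyl aldehyde
Conditions: H2 (1 atm), RhCl(PPh3)3 (10 mol%), PhH, rt
Reagents that add atoms: none
Why: Homogeneous hydrogenation with Wilkinson's catalyst should reduce the unhindered 1,1-disubstituted isopropenyl alkene and leave the trisubstituted bridge alkene, the aldehyde and the lactone untouched (as in carvone → carvotanacetone).

Step 14
Reactants: 21 isopropyl aldehyde
Product: 22 target CNP0249919.1
Conditions: RhCl3·3H2O (5 mol%), dppp (10 mol%), diglyme, 162 °C
Reagents that add atoms: none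
Why: Rh(I)-catalysed Tsuji–Wilkinson decarbonylation (formyl C–H oxidative addition, CO extrusion, C–H reductive elimination) converts CH–CHO into CH2, which also erases the epimeric centre.

Compound list
1 | (E)-cinnamaldehyde | O=C/C=C/c1ccccc1 | starting material
2 | (3S,4S,E)-4-(methoxymethoxy)-1-phenylhexa-1,5-dien-3-ol | O[C@@H](/C=C/c1ccccc1)[C@@H](OCOC)C=C | intermediate
3 | (3S,4S,E)-4-(methoxymethoxy)-1-phenylhexa-1,5-dien-3-yl prop-2-enoate | C=CC(=O)O[C@@H](/C=C/c1ccccc1)[C@@H](OCOC)C=C | intermediate
4 | (1R,2S)-2-(methoxymethoxy)-1-[(2R,3S)-3-phenyloxiran-2-yl]but-3-en-1-yl prop-2-enoate (trans-epoxide) | C=CC(=O)O[C@@H]([C@@H]1O[C@H]1c1ccccc1)[C@@H](OCOC)C=C | intermediate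
5 | (5S,6R)-5-(methoxymethoxy)-6-[(2R,3S)-3-phenyloxiran-2-yl]-5,6-dihydro-2H-pyran-2-one | O=C1O[C@@H]([C@@H]2O[C@H]2c3ccccc3)[C@@H](OCOC)C=C1 | intermediate
6 | altholactone 3-O-methoxymethyl ether | O=C1O[C@H]2[C@H](OCOC)[C@@H](c3ccccc3)O[C@H]2C=C1 | intermediate (not isolated)
7 | (+)-altholactone, (2R,3R,3aS,7aS)-3-hydroxy-2-phenyl-2,3,3a,7a-tetrahydro-5H-furo[3,2-b]pyran-5-one | O=C1O[C@H]2[C@H](O)[C@@H](c3ccccc3)O[C@H]2C=C1 | intermediate
8 | (R)-(−)-carvone | CC(=C)[C@@H]1CC=C(C)C(=O)C1 | starting material
9 | carvone hydrobromide, (5R)-5-(2-bromopropan-2-yl)-2-methylcyclohex-2-en-1-one | CC(C)(Br)[C@@H]1CC=C(C)C(=O)C1 | intermediate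
10 | car-3-en-2-one (cis-fused 3,7,7-trimethylbicyclo[4.1.0]hept-3-en-2-one) | CC1=CC[C@@H]2[C@H](C1=O)C2(C)C | intermediate (not isolated)
11 | eucarvone, 2,6,6-trimethylcyclohepta-2,4-dien-1-one | CC1=CC=CC(C)(C)CC1=O | intermediate
12 | 7-(hydroxymethylidene)-2,6,6-trimethylcyclohepta-2,4-dien-1-one (chelated enol) | CC1=CC=CC(C)(C)C(=CO)C1=O | intermediate
13 | 7-(methoxymethylidene)-2,6,6-trimethylcyclohepta-2,4-dien-1-one | CC1=CC=CC(C)(C)C(=COC)C1=O | intermediate
14 | 7-(methoxymethylidene)-2,6,6-trimethylcyclohepta-2,4-dien-1-ol (racemic) | CC1=CC=CC(C)(C)C(=COC)C1O | intermediate (not isolated)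
15 | 1-(dimethoxymethyl)-3,7,7-trimethylcyclohepta-1,3,5-triene (achiral) | COC(OC)C1=CC(C)=CC=CC1(C)C | intermediate
16 | 1-(dimethoxymethyl)-3,7,7-trimethylbicyclo[4.1.0]hepta-2,4-diene (norcaradiene tautomer; the enantiomer that is trapped) | CC1=C[C@@]2(C(OC)OC)[C@@H](C=C1)C2(C)C | intermediate (not isolated)
17 | Diels–Alder adduct: target skeleton in which the bridge CH2 carbon carries CH(OMe)2 and is bonded to a CMe2 that also bonds the neighbouring bridge CH (gem-dimethylcyclopropane syn to the C(Me)=CH bridge); lactone endo, all altholactone centres retained | CC1=C[C@@H]2[C@@H]3C(=O)O[C@H]4[C@H](O)[C@@H](c5ccccc5)O[C@H]4[C@@H]3[C@H]1[C@@]6(C(OC)OC)[C@@H]2C6(C)C | intermediate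
18 | cyclopropanecarbaldehyde (17 with CHO in place of CH(OMe)2) | CC1=C[C@@H]2[C@@H]3C(=O)O[C@H]4[C@H](O)[C@@H](c5ccccc5)O[C@H]4[C@@H]3[C@H]1[C@@]6(C=O)[C@@H]2C6(C)C | intermediate (not isolated)
19 | enol from the retro-ene step (exocyclic hydroxymethylidene on the bridge carbon, isopropenyl on its neighbour) | CC1=C[C@@H]2[C@@H]3C(=O)O[C@H]4[C@H](O)[C@@H](c5ccccc5)O[C@H]4[C@@H]3[C@H]1C(=CO)[C@@H]2C(C)=C | intermediate (not isolated)
20 | isopropenyl aldehyde: target skeleton with isopropenyl for isopropyl and CHO on the former bridge CH2 (both epimers at that carbon, left unspecified) | CC1=C[C@@H]2[C@@H]3C(=O)O[C@H]4[C@H](O)[C@@H](c5ccccc5)O[C@H]4[C@@H]3[C@H]1C(C=O)[C@@H]2C(C)=C | intermediate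
21 | isopropyl aldehyde: target carrying CHO on the bridge CH2 carbon (epimers, unspecified) | CC1=C[C@@H]2[C@@H]3C(=O)O[C@H]4[C@H](O)[C@@H](c5ccccc5)O[C@H]4[C@@H]3[C@H]1C(C=O)[C@@H]2C(C)C | intermediate
22 | CNP0249919.1 (endo adduct of (+)-altholactone across the diene of (R)-α-phellandrene) | CC1=C[C@@H]2[C@@H]3C(=O)O[C@H]4[C@H](O)[C@@H](c5ccccc5)O[C@H]4[C@@H]3[C@H]1C[C@@H]2C(C)C | target

Total step count: 14. Longest linear sequence: 9 steps (steps 6–14 from carvone; the altholactone branch, steps 1–5 and 11–14, is equally long).

Steps most likely to fail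

Step 11. The cycloaddition may be too slow, because the lactone is a weak dienophile and only the minor norcaradiene tautomer reacts; decomposition of 15 or erosion of the para/meta regioselectivity could then take over. The fallback activates the dienophile with a removable α-halogen. Altholactone 7 is brominated and dehydrobrominated (Br2, CH2Cl2, 0 °C; then Et3N) to 6-bromoaltholactone F1. Its lower LUMO should allow cycloaddition with 15 near 100 °C to the bromo adduct F2 (same endo, convex-face, anti-cyclopropane topology, bromine exo). Radical debromination (Bu3SnH, AIBN, PhH, 80 °C) then returns to adduct 17.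

Step 12. At 190 °C, retro-cycloaddition, carbonyl-ene closure of the product or decomposition of the hindered aldehyde may outrun the 1,5-hydrogen shift. The fallback opens the ring reductively instead of pericyclically. Starting from 17, the acetal is hydrolysed as before and aldehyde 18 is isolated. SmI2 (2.5 equiv), HMPA and t-BuOH in THF at −78 °C give the ketyl, whose cyclopropylcarbinyl radical should open towards the tertiary CMe2 radical; reduction and protonation give isopropyl aldehyde 21 directly. The route is rejoined at 21, and step 13 is no longer needed.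

Step 8. The ambident eucarvone enolate may react through its bicyclic (norcaradienolate) valence tautomer or at oxygen, so that formylation at C-7 is not clean. The fallback introduces the one-carbon unit by condensation with an amide acetal. Eucarvone 11 is heated with tert-butoxybis(dimethylamino)methane (neat, 100 °C) to give the enaminone F3. DIBAL-H (PhMe, −78 °C) reduces the vinylogous amide carbonyl to the amino dienol F4. CSA, MeOH and HC(OMe)3 then expel dimethylamine with allylic transposition and give triene acetal 15.

Further compounds
F1 | step 11 | 6-bromoaltholactone, (2R,3R,3aS,7aS)-6-bromo-3-hydroxy-2-phenyl-2,3,3a,7a-tetrahydro-5H-furo[3,2-b]pyran-5-one | O=C1O[C@H]2[C@H](O)[C@@H](c3ccccc3)O[C@H]2C=C1Br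
F2 | step 11 | bromo adduct (17 with Br on the lactone α-carbon, exo) | CC1=C[C@@H]2[C@]3(Br)C(=O)O[C@H]4[C@H](O)[C@@H](c5ccccc5)O[C@H]4[C@@H]3[C@H]1[C@@]6(C(OC)OC)[C@@H]2C6(C)C
F0 | step 12 | none | none
F3 | step 8 | 7-[(dimethylamino)methylidene]-2,6,6-trimethylcyclohepta-2,4-dien-1-one | CC1=CC=CC(C)(C)C(=CN(C)C)C1=O
F4 | step 8 | 7-[(dimethylamino)methylidene]-2,6,6-trimethylcyclohepta-2,4-dien-1-ol (racemic) | CC1=CC=CC(C)(C)C(=CN(C)C)C1O
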